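**Retrosynthetic overview**
- Target ⇐ hydrogenolysis of a benzyl ester and a phenolic benzyl ether, after fluoride removal of a silyl ether on the ring B hydroxymethyl group.
- Tertiary alcohol ⇐ Markovnikov hydration of a 2-methylallyl group; the (S)-carbinol C–C bond ⇐ asymmetric methallylation of a diaryl ether aldehyde with a 2-methylallyl metal fragment (key step).
- Diaryl ether ⇐ SNAr of a ring B phenol on a ring A aryl fluoride that is para to the formyl and ortho to the ester group.
- Ring A fluoride ⇐ 4-fluoro-2-methoxybenzaldehyde by ortho-lithiation/carboxylation between F and OMe; ring B phenol ⇐ creosol by ortho-formylation, demethylation, selective 3-O-benzylation, reduction and silylation.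
- No ring is constructed: both benzene rings are bought; ring B is elaborated first, ring A second, they are joined through the ether oxygen, and the side chain is then built on ring A.

Assumption: the target is the single (S)-enantiomer encoded by the SMILES (benzylic carbinol S; no other stereocentre).

**Route**

Step 1
Reactants: 1 2-methoxy-4-methylphenol (creosol)
Product: 3 2-hydroxy-3-methoxy-5-methylbenzaldehyde, via magnesium salt of 2-(hydroxymethyl)-6-methoxy-4-methylphenol 2 (not isolated)
Conditions: MgCl2, Et3N, (CH2O)n, MeCN, reflux; 1 M HCl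
Reagents that add atoms: formaldehyde (from paraformaldehyde) C=O
Why: Magnesium-mediated ortho-formylation (Casnati–Skattebøl): the magnesium phenoxide delivers formaldehyde only to the single free ortho position, and the benzylic alkoxide 2 is oxidised to the aldehyde by a second equivalent of formaldehyde (Oppenauer-type hydride transfer).

Step 2
Reactants: 3 2-hydroxy-3-methoxy-5-methylbenzaldehyde
Product: 4 2,3-dihydroxy-5-methylbenzaldehyde
Conditions: BBr3, CH2Cl2, −78 °C → rt; H2O
Reagents that add atoms: none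
Why: Lewis-acid O-demethylation of an aryl methyl ether with BBr3, which leaves the aldehyde and the ring methyl group untouched.

Step 3
Reactants: 4 2,3-dihydroxy-5-methylbenzaldehyde
Product: 6 3-(benzyloxy)-2-hydroxy-5-methylbenzaldehyde, via disodium 3-formyl-5-methylbenzene-1,2-diolate 5 (not isolated)
Conditions: NaH (2.2 equiv), DMSO, rt; BnBr (1.0 equiv), rt; 1 M HCl
Reagents that add atoms: benzyl bromide BrCc1ccccc1
Why: Regioselective Williamson etherification of dianion 5, in which the 2-phenoxide is deactivated by conjugation and chelation with the ortho-formyl group, so one equivalent of BnBr alkylates the more nucleophilic 3-phenoxide.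

Step 4
Reactants: 6 3-(benzyloxy)-2-hydroxy-5-methylbenzaldehyde
Product: 7 2-(benzyloxy)-6-(hydroxymethyl)-4-methylphenol
Conditions: NaBH4, MeOH/THF, 0 °C
Reagents that add atoms: none
Why: Chemoselective borohydride reduction of the aldehyde to the benzylic alcohol, with the benzyl ether and phenol inert.

Step 5
Reactants: 7 2-(benzyloxy)-6-(hydroxymethyl)-4-methylphenol
Product: 8 2-(benzyloxy)-4-methyl-6-{[(triisopropylsilyl)oxy]methyl}phenol
Conditions: TIPSCl (1.05 equiv), imidazole, CH2Cl2, 0 °C → rt
Reagents that add atoms: chlorotriisopropylsilane CC(C)[Si](Cl)(C(C)C)C(C)C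
Why: Chemoselective O-silylation, because the bulky silyl chloride reacts with the unhindered primary alcohol much faster than with the 2,6-disubstituted phenol (any aryl silyl ether formed is cleaved again by brief K2CO3/MeOH).

Step 6
Reactants: 9 4-fluoro-2-methoxybenzaldehyde
Product: 10 2-(4-fluoro-2-methoxyphenyl)-1,3-dioxolane
Conditions: HOCH2CH2OH, p-TsOH (cat.), toluene, reflux (Dean–Stark)
Reagents that add atoms: ethane-1,2-diol OCCO
Why: Acid-catalysed acetalisation with azeotropic water removal masks the aldehyde for the organolithium step.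

Step 7
Reactants: 10 2-(4-fluoro-2-methoxyphenyl)-1,3-dioxolane
Product: 13 6-fluoro-3-formyl-2-methoxybenzoic acid, via [3-(1,3-dioxolan-2-yl)-6-fluoro-2-methoxyphenyl]lithium 11 (not isolated), via lithium 3-(1,3-dioxolan-2-yl)-6-fluoro-2-methoxybenzoate 12 (not isolated)
Conditions: s-BuLi, TMEDA, THF, −78 °C; CO2; then 2 M HCl, THF, rt
Reagents that add atoms: carbon dioxide O=C=O; water O
Why: Directed ortho-metalation at the most acidic C–H (flanked by F and OMe, held at −78 °C to avoid LiF loss), CO2 trapping to the carboxylate, and acetal hydrolysis in the acidic work-up to return the aldehyde.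

Step 8
Reactants: 13 6-fluoro-3-formyl-2-methoxybenzoic acid
Product: 14 benzyl 6-fluoro-3-formyl-2-methoxybenzoate
Conditions: BnBr, KHCO3, DMF, rt
Reagents that add atoms: benzyl bromide BrCc1ccccc1
Why: SN2 O-alkylation of the carboxylate gives a benzyl ester, chosen because this di-ortho-substituted benzoate can later be freed by hydrogenolysis instead of a sluggish saponification.

Step 9
Reactants: 14 benzyl 6-fluoro-3-formyl-2-methoxybenzoate; 8 2-(benzyloxy)-4-methyl-6-{[(triisopropylsilyl)oxy]methyl}phenol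
Product: 15 benzyl 6-[2-(benzyloxy)-4-methyl-6-{[(triisopropylsilyl)oxy]methyl}phenoxy]-3-formyl-2-methoxybenzoate
Conditions: K2CO3, DMF, 60 °C
Reagents that add atoms: none
Why: Nucleophilic aromatic substitution (SNAr) in which the fluoride, para to the formyl and ortho to the ester group, is displaced by the phenoxide of 8 through a Meisenheimer complex without any metal catalyst.

Step 10
Reactants: 15 benzyl 6-[2-(benzyloxy)-4-methyl-6-{[(triisopropylsilyl)oxy]methyl}phenoxy]-3-formyl-2-methoxybenzoate; 16 2-methylallylmagnesium chloride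
Product: 18 benzyl 6-[2-(benzyloxy)-4-methyl-6-{[(triisopropylsilyl)oxy]methyl}phenoxy]-3-[(1S)-1-hydroxy-3-methylbut-3-en-1-yl]-2-methoxybenzoate, via diisopinocampheylborinate ester of the homoallylic alcohol 17 (not isolated)
Conditions: (−)-Ipc2BOMe + 16, Et2O, −78 °C → rt; then 15, −78 °C; NaBO3·4H2O, THF/H2O, rt
Reagents that add atoms: none
Why: Brown asymmetric methallylboration (carbonyl allylation through a closed chair transition state), in which the 2-methylallyl-diisopinocampheylborane made in the flask from 16 and (−)-Ipc2BOMe [from (+)-α-pinene] adds to the Si face of the aryl aldehyde and so sets the (S)-carbinol (about 90% ee or better expected), while ester, ethers and silyl ether are inert and perborate oxidation releases the alcohol.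

Step 11
Reactants: 18 benzyl 6-[2-(benzyloxy)-4-methyl-6-{[(triisopropylsilyl)oxy]methyl}phenoxy]-3-[(1S)-1-hydroxy-3-methylbut-3-en-1-yl]-2-methoxybenzoate
Product: 19 benzyl 6-[2-(benzyloxy)-4-methyl-6-{[(triisopropylsilyl)oxy]methyl}phenoxy]-3-[(1S)-1,3-dihydroxy-3-methylbutyl]-2-methoxybenzoate
Conditions: Co(acac)2 (20 mol%), PhSiH3, O2 (1 atm), THF, rt
Reagents that add atoms: dioxygen O=O
Why: Mukaiyama hydration (hydrogen-atom transfer to the 1,1-disubstituted alkene, O2 capture of the tertiary radical, reduction of the peroxide) gives the Markovnikov tertiary alcohol under neutral conditions that do not touch the benzylic stereocentre or the protecting groups.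

Step 12
Reactants: 19 benzyl 6-[2-(benzyloxy)-4-methyl-6-{[(triisopropylsilyl)oxy]methyl}phenoxy]-3-[(1S)-1,3-dihydroxy-3-methylbutyl]-2-methoxybenzoate
Product: 20 benzyl 6-[2-(benzyloxy)-6-(hydroxymethyl)-4-methylphenoxy]-3-[(1S)-1,3-dihydroxy-3-methylbutyl]-2-methoxybenzoate
Conditions: TBAF, AcOH (1:1), THF, rt → 40 °C
Reagents that add atoms: none
Why: Fluoride-mediated desilylation, buffered with acetic acid so that no basic alkoxide endangers the benzyl ester, frees the primary benzylic alcohol.

Step 13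
Reactants: 20 benzyl 6-[2-(benzyloxy)-6-(hydroxymethyl)-4-methylphenoxy]-3-[(1S)-1,3-dihydroxy-3-methylbutyl]-2-methoxybenzoate
Product: 21 6-[2-hydroxy-6-(hydroxymethyl)-4-methylphenoxy]-3-[(1S)-1,3-dihydroxy-3-methylbutyl]-2-methoxybenzoic acid
Conditions: H2 (1 atm), 10% Pd/C, EtOAc, rt, stopped at full conversion
Reagents that add atoms: none
Why: Catalytic hydrogenolysis cleaves the benzyl ester and the phenolic benzyl ether, both much faster than benzylic alcohol C–O bonds under neutral conditions at 1 atm, and gives the target with the (S)-centre unchanged.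

**Compound list**
1 | 2-methoxy-4-methylphenol (creosol) | COc1cc(C)ccc1O | starting material
2 | magnesium salt of 2-(hydroxymethyl)-6-methoxy-4-methylphenol | COc1cc(C)cc(C[O-])c1[O-].[Mg+2] | intermediate
3 | 2-hydroxy-3-methoxy-5-methylbenzaldehyde | COc1cc(C)cc(C=O)c1O | intermediate
4 | 2,3-dihydroxy-5-methylbenzaldehyde | Cc1cc(O)c(O)c(C=O)c1 | intermediate
5 | disodium 3-formyl-5-methylbenzene-1,2-diolate | Cc1cc([O-])c([O-])c(C=O)c1.[Na+].[Na+] | intermediate
6 | 3-(benzyloxy)-2-hydroxy-5-methylbenzaldehyde | Cc1cc(OCc2ccccc2)c(O)c(C=O)c1 | intermediate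
7 | 2-(benzyloxy)-6-(hydroxymethyl)-4-methylphenol | Cc1cc(OCc2ccccc2)c(O)c(CO)c1 | intermediate
8 | 2-(benzyloxy)-4-methyl-6-{[(triisopropylsilyl)oxy]methyl}phenol | Cc1cc(OCc2ccccc2)c(O)c(CO[Si](C(C)C)(C(C)C)C(C)C)c1 | intermediate
9 | 4-fluoro-2-methoxybenzaldehyde | COc1cc(F)ccc1C=O | starting material
10 | 2-(4-fluoro-2-methoxyphenyl)-1,3-dioxolane | COc1cc(F)ccc1C1OCCO1 | intermediate
11 | [3-(1,3-dioxolan-2-yl)-6-fluoro-2-methoxyphenyl]lithium | COc1c([Li])c(F)ccc1C1OCCO1 | intermediate
12 | lithium 3-(1,3-dioxolan-2-yl)-6-fluoro-2-methoxybenzoate | COc1c(C(=O)[O-])c(F)ccc1C1OCCO1.[Li+] | intermediate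
13 | 6-fluoro-3-formyl-2-methoxybenzoic acid | COc1c(C=O)ccc(F)c1C(=O)O | intermediate
14 | benzyl 6-fluoro-3-formyl-2-methoxybenzoate | COc1c(C=O)ccc(F)c1C(=O)OCc1ccccc1 | intermediate
15 | benzyl 6-[2-(benzyloxy)-4-methyl-6-{[(triisopropylsilyl)oxy]methyl}phenoxy]-3-formyl-2-methoxybenzoate | COc1c(C=O)ccc(Oc2c(OCc3ccccc3)cc(C)cc2CO[Si](C(C)C)(C(C)C)C(C)C)c1C(=O)OCc1ccccc1 | intermediate
16 | 2-methylallylmagnesium chloride | CC(=C)C[Mg]Cl | starting material
17 | benzyl 6-[2-(benzyloxy)-4-methyl-6-{[(triisopropylsilyl)oxy]methyl}phenoxy]-3-[(1S)-1-[(diisopinocampheylboranyl)oxy]-3-methylbut-3-en-1-yl]-2-methoxybenzoate | COc1c([C@@H](OB([C@@H]2C[C@@H]3C[C@H]([C@H]2C)C3(C)C)[C@@H]2C[C@@H]3C[C@H]([C@H]2C)C3(C)C)CC(C)=C)ccc(Oc2c(OCc3ccccc3)cc(C)cc2CO[Si](C(C)C)(C(C)C)C(C)C)c1C(=O)OCc1ccccc1 | intermediate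
18 | benzyl 6-[2-(benzyloxy)-4-methyl-6-{[(triisopropylsilyl)oxy]methyl}phenoxy]-3-[(1S)-1-hydroxy-3-methylbut-3-en-1-yl]-2-methoxybenzoate | COc1c([C@@H](O)CC(C)=C)ccc(Oc2c(OCc3ccccc3)cc(C)cc2CO[Si](C(C)C)(C(C)C)C(C)C)c1C(=O)OCc1ccccc1 | intermediate
19 | benzyl 6-[2-(benzyloxy)-4-methyl-6-{[(triisopropylsilyl)oxy]methyl}phenoxy]-3-[(1S)-1,3-dihydroxy-3-methylbutyl]-2-methoxybenzoate | COc1c([C@@H](O)CC(C)(C)O)ccc(Oc2c(OCc3ccccc3)cc(C)cc2CO[Si](C(C)C)(C(C)C)C(C)C)c1C(=O)OCc1ccccc1 | intermediate
20 | benzyl 6-[2-(benzyloxy)-6-(hydroxymethyl)-4-methylphenoxy]-3-[(1S)-1,3-dihydroxy-3-methylbutyl]-2-methoxybenzoate | COc1c([C@@H](O)CC(C)(C)O)ccc(Oc2c(OCc3ccccc3)cc(C)cc2CO)c1C(=O)OCc1ccccc1 | intermediate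
21 | 6-[2-hydroxy-6-(hydroxymethyl)-4-methylphenoxy]-3-[(1S)-1,3-dihydroxy-3-methylbutyl]-2-methoxybenzoic acid | COc1c([C@@H](O)CC(C)(C)O)ccc(Oc2c(O)cc(C)cc2CO)c1C(=O)O | target

**Totals**
Total step count: 13. Longest linear sequence: 10 steps (from 1 through steps 1–5 and 9–13 to 21).

**Three steps most likely to fail, with fallbacks**

Step 9 (SNAr). The phenoxide of 8 is flanked on both sides, and liberated fluoride could attack silicon. Fallback: couple before silylating. Set out from 7 and 14. K2CO3 in DMSO at rt to 40 °C arylates only the phenoxide of the unprotected diol 7 (the aliphatic hydroxyl is not deprotonated, and no silicon is present when fluoride is released). This gives benzyl 6-[2-(benzyloxy)-6-(hydroxymethyl)-4-methylphenoxy]-3-formyl-2-methoxybenzoate F1. TIPSCl and imidazole in CH2Cl2 then silylate its only hydroxyl group, and the route is rejoined at 15.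

Step 10 (asymmetric methallylation). The enantiomeric excess may fall short with this ortho-substituted, electron-rich aldehyde. Fallback: correct the stereocentre by reagent-controlled ketone reduction. Set out from 19 of insufficient enantiomeric purity. MnO2 in CH2Cl2 oxidises the only free benzylic alcohol (the tertiary alcohol is inert) to benzyl 6-[2-(benzyloxy)-4-methyl-6-{[(triisopropylsilyl)oxy]methyl}phenoxy]-3-(3-hydroxy-3-methylbutanoyl)-2-methoxybenzoate F2. Corey–Bakshi–Shibata reduction with (R)-2-methyl-CBS-oxazaborolidine and BH3·SMe2 in THF at −20 °C, with the aryl group as the large substituent, delivers the (S)-alcohol and comes back to the route at 19.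

Step 11 (Mukaiyama hydration). Simple reduction of the alkene or oxidation at the benzylic carbinol may compete under the radical conditions. Fallback: replace hydration by oxidative cleavage and methyl addition. Set out from 18. Ozonolysis (O3, CH2Cl2/MeOH, −78 °C; Me2S) gives benzyl 6-[2-(benzyloxy)-4-methyl-6-{[(triisopropylsilyl)oxy]methyl}phenoxy]-3-[(1S)-1-hydroxy-3-oxobutyl]-2-methoxybenzoate F3. MeMgBr with CeCl3 in THF at −78 °C adds to the methyl ketone (the di-ortho-substituted benzyl ester is too hindered to react), and the route is rejoined at 19.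

**Further compounds**
F1 | step 9 | benzyl 6-[2-(benzyloxy)-6-(hydroxymethyl)-4-methylphenoxy]-3-formyl-2-methoxybenzoate | COc1c(C=O)ccc(Oc2c(OCc3ccccc3)cc(C)cc2CO)c1C(=O)OCc1ccccc1
F2 | step 10 | benzyl 6-[2-(benzyloxy)-4-methyl-6-{[(triisopropylsilyl)oxy]methyl}phenoxy]-3-(3-hydroxy-3-methylbutanoyl)-2-methoxybenzoate | COc1c(C(=O)CC(C)(C)O)ccc(Oc2c(OCc3ccccc3)cc(C)cc2CO[Si](C(C)C)(C(C)C)C(C)C)c1C(=O)OCc1ccccc1
F3 | step 11 | benzyl 6-[2-(benzyloxy)-4-methyl-6-{[(triisopropylsilyl)oxy]methyl}phenoxy]-3-[(1S)-1-hydroxy-3-oxobutyl]-2-methoxybenzoate | COc1c([C@@H](O)CC(C)=O)ccc(Oc2c(OCc3ccccc3)cc(C)cc2CO[Si](C(C)C)(C(C)C)C(C)C)c1C(=O)OCc1ccccc1
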